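The whole route rests on cutting the C6a–C6b bond of dihydrofuran ring C. It uses the fact that O11 (on C11a) and ring D carbon C6b (on C6a) sit on one face of ring B. Both can therefore be delivered by anti attack on the two carbons of one enantioenriched C6a–C11a chromene oxide, oxygen first and carbon second. In a single operation the key step frees O9 as a phenoxide and lets C6b, para to it and ortho to O11, displace a C6a sulfonate with inversion. This closes ring C and sets C6a. The precursor is the mesylate of a trans-4-aryloxychroman-3-ol bearing the ring A bromide and the ring D prenyl, allyl ether and dimethylpropargyl ether.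

Key step: step 12

**Remarks before the steps**
- Numbering: coupled compounds use pterocarpan numbering. Chroman C2, C3 and C4 correspond to C6, C6a and C11a.
- Assumption: the sense of induction in step 9 is taken from 2,2-dimethylchromenes and indene, where the (R,R)-salen ligand makes the benzylic epoxide carbon R. If it were reversed, the (S,S)-complex would be used.
- O9 in the cyclisation substrate: an O9 alkyl ether squeezed between the C10 prenyl group and O8 is twisted out of conjugation. O11 is also deconjugated in the closure geometry. A neutral ring D would therefore be a weak nucleophile, so O9 is released as a phenoxide at the moment of closure.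
- Leaving group: a mesylate replaces a super-leaving group. With an equatorial leaving group the C11a–C11b bond of electron-rich ring A is antiperiplanar to it, and its shift (ring contraction to an O11-stabilised cation) would accompany easy ionisation.
- O3 protection: O3 carries triisopropylsilyl, a weaker donor than an alkyl ether. It is stable to phenoxides and slow in O-to-C silyl shift.
- O8 substituent: O8 carries its dimethylpropargyl group from the start. No silicon then sits next to the O9 phenoxide, and one later step is saved.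

**Step 1**
Reactants: 1 2,4-dihydroxybenzaldehyde; 2 1-bromo-3-methylbut-2-ene (prenyl bromide)
Product: 3 2,4-dihydroxy-3-(3-methylbut-2-enyl)benzaldehyde
Conditions: KOH, H2O, 0 °C to rt
Reagents that add atoms: none
Why: C-alkylation of an ambident resorcinolate in water, where hydrogen bonding shields the oxygens and the carbon between them (C3) is the most nucleophilic one; O-prenyl and C5-prenyl isomers are removed by chromatography at this cheap first stage.

**Step 2**
Reactants: 3 2,4-dihydroxy-3-(3-methylbut-2-enyl)benzaldehyde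
Product: 4 2-hydroxy-3-(3-methylbut-2-enyl)-4-(triisopropylsilyloxy)benzaldehyde
Conditions: TIPSCl, imidazole, DMF, 0 °C
Reagents that add atoms: triisopropylsilyl chloride, CC(C)[Si](Cl)(C(C)C)C(C)C
Why: Chemoselective O-silylation: the C2 hydroxyl is hydrogen-bonded to the aldehyde and flanked on both sides, so only the C4 hydroxyl (the future O11) reacts, and the bulky silyl ether survives steps 3 to 5 and falls to fluoride in step 6.

**Step 3**
Reactants: 4 2-hydroxy-3-(3-methylbut-2-enyl)-4-(triisopropylsilyloxy)benzaldehyde
Product: 5 2-(allyloxy)-3-(3-methylbut-2-enyl)-4-(triisopropylsilyloxy)benzaldehyde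
Conditions: allyl alcohol, PPh3, DIAD, THF, 0 °C to rt
Reagents that add atoms: allyl alcohol, C=CCO
Why: Mitsunobu etherification of the acidic salicylaldehyde-type phenol (the future O9) with a primary alcohol under neutral conditions, which avoids the carbonate bases that could cleave a silyl ether para to a formyl group.

**Step 4**
Reactants: 5 2-(allyloxy)-3-(3-methylbut-2-enyl)-4-(triisopropylsilyloxy)benzaldehyde
Product: 7 2-(allyloxy)-3-(3-methylbut-2-enyl)-4-(triisopropylsilyloxy)phenol, via aryl formate 6 (not isolated)
Conditions: 30% aq H2O2, KHSO4 (cat.), MeOH, 0 °C to rt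
Reagents that add atoms: hydrogen peroxide, OO
Why: Acid-catalysed Dakin-type (Baeyer–Villiger) oxidation in which H2O2 adds to the aldehyde, the electron-rich aryl group (para silyloxy, ortho allyloxy) migrates to oxygen and formate 6 is methanolysed in situ; no peracid is present, so the prenyl and allyl double bonds are not epoxidised, and the acid is kept catalytic and cold to spare the prenyl group.

**Step 5**
Reactants: 7 2-(allyloxy)-3-(3-methylbut-2-enyl)-4-(triisopropylsilyloxy)phenol; 8 3-chloro-3-methylbut-1-yne
Product: 9 [3-(allyloxy)-4-(2-methylbut-3-yn-2-yloxy)-2-(3-methylbut-2-enyl)phenoxy]triisopropylsilane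
Conditions: CuCl2·2H2O (1 mol %), DBU, MeCN, 0 °C
Reagents that add atoms: none
Why: Copper-catalysed O-alkylation of a phenol with a tertiary propargylic chloride, the standard entry to aryl 1,1-dimethylpropargyl ethers; the new hydroxyl (O8) is the only free one, so no regiochemical question arises.

**Step 6**
Reactants: 9 [3-(allyloxy)-4-(2-methylbut-3-yn-2-yloxy)-2-(3-methylbut-2-enyl)phenoxy]triisopropylsilane
Product: 10 3-(allyloxy)-4-(2-methylbut-3-yn-2-yloxy)-2-(3-methylbut-2-enyl)phenol
Conditions: Bu4NF, AcOH, THF, 0 °C
Reagents that add atoms: none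
Why: Fluoride cleavage of the aryl silyl ether, buffered with acetic acid, frees O11–H and leaves the allyl, propargyl and prenyl groups untouched.

**Step 7**
Reactants: 11 5-bromo-2,4-dihydroxybenzaldehyde
Product: 12 5-bromo-2-hydroxy-4-(triisopropylsilyloxy)benzaldehyde
Conditions: TIPSCl, imidazole, DMF, 0 °C
Reagents that add atoms: triisopropylsilyl chloride, CC(C)[Si](Cl)(C(C)C)C(C)C
Why: Chemoselective O-silylation of the non-chelated, more acidic C4 hydroxyl (the future O3), on the same grounds as in step 2.

**Step 8**
Reactants: 12 5-bromo-2-hydroxy-4-(triisopropylsilyloxy)benzaldehyde; 13 vinyltriphenylphosphonium bromide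
Product: 14 6-bromo-7-(triisopropylsilyloxy)-2H-chromene
Conditions: NaH, THF, 0 °C; then 13, reflux
Reagents that add atoms: none
Why: Oxa-Michael addition of the phenoxide to the vinylphosphonium salt followed by intramolecular Wittig olefination (Schweizer chromene synthesis) builds C6 and C6a in one operation; because every molecule is present as its phenoxide, the para silyl ether is a poor leaving group and should stay in place.

**Step 9**
Reactants: 14 6-bromo-7-(triisopropylsilyloxy)-2H-chromene
Product: 15 (3S,4R)-6-bromo-3,4-epoxy-7-(triisopropylsilyloxy)chroman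
Conditions: (R,R)-N,N'-bis(3,5-di-tert-butylsalicylidene)-1,2-cyclohexanediaminomanganese chloride [(R,R)-(salen)MnCl, 4 mol %], 4-phenylpyridine N-oxide, aq NaOCl (pH 11.3), CH2Cl2, 0 °C
Reagents that add atoms: sodium hypochlorite, [Na+].[O-]Cl
Why: Jacobsen–Katsuki epoxidation of a cis-disubstituted, aryl-conjugated cyclic alkene, in which the oxo-manganese salen species approaches side-on and the (R,R)-ligand directs oxygen to the face that makes the benzylic carbon R, setting both epoxide carbons (3S,4R) in one event; the basic two-phase medium protects the acid-labile epoxide, which is used without chromatography.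

**Step 10**
Reactants: 15 (3S,4R)-6-bromo-3,4-epoxy-7-(triisopropylsilyloxy)chroman; 10 3-(allyloxy)-4-(2-methylbut-3-yn-2-yloxy)-2-(3-methylbut-2-enyl)phenol
Product: 16 (3S,4S)-trans-6-bromo-4-[3-(allyloxy)-4-(2-methylbut-3-yn-2-yloxy)-2-(3-methylbut-2-enyl)phenoxy]-7-(triisopropylsilyloxy)chroman-3-ol
Conditions: Cs2CO3 (20 mol %), MeCN, 0 °C to rt
Reagents that add atoms: none
Why: Base-catalysed SN2 opening of a 3,4-epoxychroman by a phenoxide at the benzylic carbon (trans-diaxial opening, a known reaction of chromene oxides): attack anti to the epoxide oxygen inverts C11a (4R to 4S) and leaves the C6a–O bond untouched, giving the trans alcohol, while catalytic base, an aprotic solvent and low temperature keep the reaction away from ionisation and from attack on silicon.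

**Step 11**
Reactants: 16 (3S,4S)-trans-6-bromo-4-[3-(allyloxy)-4-(2-methylbut-3-yn-2-yloxy)-2-(3-methylbut-2-enyl)phenoxy]-7-(triisopropylsilyloxy)chroman-3-ol
Product: 17 methanesulfonate of 16, (3S,4S)
Conditions: MsCl, Et3N, CH2Cl2, −20 to 0 °C
Reagents that add atoms: methanesulfonyl chloride, CS(=O)(=O)Cl
Why: Sulfonylation of the secondary alcohol with retention at C6a; a mesylate is reactive enough for an intramolecular SN2 displacement yet, with two β-oxygen atoms, slow to ionise, and it is inert to zerovalent palladium.

**Step 12**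
Reactants: 17 methanesulfonate of 16, (3S,4S)
Product: 19 (6aR,11aR)-2-bromo-9-hydroxy-8-(2-methylbut-3-yn-2-yloxy)-10-(3-methylbut-2-enyl)-3-(triisopropylsilyloxy)pterocarpan, via sodium phenoxide 18 (not isolated)
Conditions: Pd(PPh3)4 (5 mol %), p-TolSO2Na (1.05 equiv), degassed DMF, rt; then 50 °C
Reagents that add atoms: none
Why: Proposed new method: zerovalent palladium ionises the O9 allyl ether and the sulfinate captures the π-allyl fragment (Tsuji–Trost deallylation), leaving sodium phenoxide 18, whose carbon C6b (para to the O9 oxide, ortho to O11) attacks C6a from the face opposite the mesylate, after which a proton shift restores ring D as the free O9 phenol. The closest known reaction types are the intramolecular C-alkylation of phenolates by secondary sulfonates (aryl participation with inversion) and, on the neutral side, the invertive Friedel–Crafts cyclisation of electron-rich arenes onto secondary sulfonates; neither has been shown on a 4-aryloxychroman-3-yl sulfonate. Ring C closes in a 5-exo-tet mode (C6b, C10a, O11, C11a and C6a in the ring, the mesylate outside it), made possible by the trans-diaxial half-chair of the C2-unsubstituted chroman, in which the arene hanging from axial O11 lies over the rear lobe of the C6a–O bond. The new stereocentre C6a is set by inversion of the carbinol carbon fixed in step 9, so the C6a–C6b bond ends cis to C11a–O11 (6aR,11aR), while C11a is not touched. The step needs substitution to beat ionisation (shift of ring A with ring contraction, hydride shift) and elimination, and it needs attack through carbon: this is secured by a moderate leaving group in an aprotic medium, a phenoxide in place of a twisted and weakly donating ether at O9, the bromine and silyl ether that damp ring A, and the geometry, since O9 cannot reach C6a and C6b is the only free carbon within reach.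

**Step 13**
Reactants: 19 (6aR,11aR)-2-bromo-9-hydroxy-8-(2-methylbut-3-yn-2-yloxy)-10-(3-methylbut-2-enyl)-3-(triisopropylsilyloxy)pterocarpan
Product: 20 (6aR,11aR)-2-bromo-9-hydroxy-10-(3-methylbut-2-enyl)-3-(triisopropylsilyloxy)pterocarpan with a 2,2-dimethyl-2H-pyran ring fused at C7–C8 (pyran oxygen on C8)
Conditions: o-xylene, 140 °C, argon
Reagents that add atoms: none
Why: Thermal aromatic propargyl Claisen rearrangement to C7, the only free position ortho to O8, followed in the same pot by hydrogen shift and oxa-6π electrocyclisation, the standard route from aryl 1,1-dimethylpropargyl ethers to 2,2-dimethyl-2H-chromenes; no stereocentre is touched.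

**Step 14**
Reactants: 20 ring D chromene bromide (as in step 13); 21 3-methylbut-2-enal
Product: 23 (6aR,11aR)-2-(1-hydroxy-3-methylbut-2-enyl) analogue of 20 (bromine replaced; carbinol carbon as a mixture of epimers), via dilithiated arene 22 (not isolated)
Conditions: n-BuLi (2.2 equiv), THF, −78 °C; then 21, −78 °C; aq NH4Cl
Reagents that add atoms: none
Why: Deprotonation of O9–H and bromine–lithium exchange, then 1,2-addition of the aryllithium to the enal; at −78 °C the bulky triisopropylsilyl group should not undergo the O-to-C (retro-Brook) shift, and the new carbinol centre, formed without control, is erased in step 15.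

**Step 15**
Reactants: 23 (6aR,11aR)-2-(1-hydroxy-3-methylbut-2-enyl) analogue of 20
Product: 25 lespecyrtin E4, via desilylated triol 24 (not isolated)
Conditions: Bu4NF, AcOH, THF, 0 °C; then PPTS (10 mol %), CH2Cl2, rt
Reagents that add atoms: none
Why: Fluoride desilylation followed by acid-catalysed cyclodehydration of an ortho-hydroxyaryl allylic alcohol to a 2,2-dimethyl-2H-chromene (ionisation of the doubly activated benzylic–allylic alcohol and closure of O3 on the tertiary terminus), a known chromene synthesis; the acid is too weak to add O9–H to the prenyl group, and any reversible opening of the C11a–O11 bond can only re-close cis to the fixed C6a centre.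

**Compound list**

1 | 2,4-dihydroxybenzaldehyde | O=Cc1ccc(O)cc1O | starting material
2 | 1-bromo-3-methylbut-2-ene (prenyl bromide) | CC(C)=CCBr | starting material
3 | 2,4-dihydroxy-3-(3-methylbut-2-enyl)benzaldehyde | O=Cc1ccc(O)c(CC=C(C)C)c1O | intermediate
4 | 2-hydroxy-3-(3-methylbut-2-enyl)-4-(triisopropylsilyloxy)benzaldehyde | O=Cc1ccc(O[Si](C(C)C)(C(C)C)C(C)C)c(CC=C(C)C)c1O | intermediate
5 | 2-(allyloxy)-3-(3-methylbut-2-enyl)-4-(triisopropylsilyloxy)benzaldehyde | O=Cc1ccc(O[Si](C(C)C)(C(C)C)C(C)C)c(CC=C(C)C)c1OCC=C | intermediate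
6 | 2-(allyloxy)-3-(3-methylbut-2-enyl)-4-(triisopropylsilyloxy)phenyl formate | O=COc1ccc(O[Si](C(C)C)(C(C)C)C(C)C)c(CC=C(C)C)c1OCC=C | intermediate
7 | 2-(allyloxy)-3-(3-methylbut-2-enyl)-4-(triisopropylsilyloxy)phenol | Oc1ccc(O[Si](C(C)C)(C(C)C)C(C)C)c(CC=C(C)C)c1OCC=C | intermediate
8 | 3-chloro-3-methylbut-1-yne | C#CC(C)(C)Cl | starting material
9 | [3-(allyloxy)-4-(2-methylbut-3-yn-2-yloxy)-2-(3-methylbut-2-enyl)phenoxy]triisopropylsilane | C#CC(C)(C)Oc1ccc(O[Si](C(C)C)(C(C)C)C(C)C)c(CC=C(C)C)c1OCC=C | intermediate
10 | 3-(allyloxy)-4-(2-methylbut-3-yn-2-yloxy)-2-(3-methylbut-2-enyl)phenol | C#CC(C)(C)Oc1ccc(O)c(CC=C(C)C)c1OCC=C | intermediate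
11 | 5-bromo-2,4-dihydroxybenzaldehyde | O=Cc1cc(Br)c(O)cc1O | starting material
12 | 5-bromo-2-hydroxy-4-(triisopropylsilyloxy)benzaldehyde | O=Cc1cc(Br)c(O[Si](C(C)C)(C(C)C)C(C)C)cc1O | intermediate
13 | vinyltriphenylphosphonium bromide | [Br-].C=C[P+](c1ccccc1)(c1ccccc1)c1ccccc1 | starting material
14 | 6-bromo-7-(triisopropylsilyloxy)-2H-chromene | Brc1cc2C=CCOc2cc1O[Si](C(C)C)(C(C)C)C(C)C | intermediate
15 | (3S,4R)-6-bromo-3,4-epoxy-7-(triisopropylsilyloxy)chroman | O1[C@@H]2c3cc(Br)c(O[Si](C(C)C)(C(C)C)C(C)C)cc3OC[C@H]12 | intermediate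
16 | (3S,4S)-trans-6-bromo-4-[3-(allyloxy)-4-(2-methylbut-3-yn-2-yloxy)-2-(3-methylbut-2-enyl)phenoxy]-7-(triisopropylsilyloxy)chroman-3-ol | CC(C)=CCc1c(OCC=C)c(OC(C)(C)C#C)ccc1O[C@H]1c2cc(Br)c(O[Si](C(C)C)(C(C)C)C(C)C)cc2OC[C@@H]1O | intermediate
17 | (3S,4S)-methanesulfonate of 16 | CC(C)=CCc1c(OCC=C)c(OC(C)(C)C#C)ccc1O[C@H]1c2cc(Br)c(O[Si](C(C)C)(C(C)C)C(C)C)cc2OC[C@@H]1OS(C)(=O)=O | intermediate
18 | sodium O9 phenoxide of deallylated 17 | CC(C)=CCc1c([O-])c(OC(C)(C)C#C)ccc1O[C@H]1c2cc(Br)c(O[Si](C(C)C)(C(C)C)C(C)C)cc2OC[C@@H]1OS(C)(=O)=O.[Na+] | intermediate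
19 | (6aR,11aR)-2-bromo-9-hydroxy-8-(2-methylbut-3-yn-2-yloxy)-10-(3-methylbut-2-enyl)-3-(triisopropylsilyloxy)pterocarpan | CC(C)=CCc1c(O)c(OC(C)(C)C#C)cc2c1O[C@H]1c3cc(Br)c(O[Si](C(C)C)(C(C)C)C(C)C)cc3OC[C@@H]21 | intermediate
20 | (6aR,11aR)-2-bromo-9-hydroxy-10-(3-methylbut-2-enyl)-3-(triisopropylsilyloxy)pterocarpan with a 2,2-dimethyl-2H-pyran fused at C7–C8 (oxygen on C8) | CC(C)=CCc1c(O)c2c(c3c1O[C@H]1c4cc(Br)c(O[Si](C(C)C)(C(C)C)C(C)C)cc4OC[C@@H]31)C=CC(C)(C)O2 | intermediate
21 | 3-methylbut-2-enal | CC(C)=CC=O | starting material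
22 | C2-lithio O9-lithium phenoxide derived from 20 | CC(C)=CCc1c([O-])c2c(c3c1O[C@H]1c4cc([Li])c(O[Si](C(C)C)(C(C)C)C(C)C)cc4OC[C@@H]31)C=CC(C)(C)O2.[Li+] | intermediate
23 | (6aR,11aR)-2-(1-hydroxy-3-methylbut-2-enyl) analogue of 20, carbinol epimers | CC(C)=CCc1c(O)c2c(c3c1O[C@H]1c4cc(C(O)C=C(C)C)c(O[Si](C(C)C)(C(C)C)C(C)C)cc4OC[C@@H]31)C=CC(C)(C)O2 | intermediate
24 | 3-hydroxy (desilylated) analogue of 23 | CC(C)=CCc1c(O)c2c(c3c1O[C@H]1c4cc(C(O)C=C(C)C)c(O)cc4OC[C@@H]31)C=CC(C)(C)O2 | intermediate
25 | lespecyrtin E4, (6aR,11aR) | CC(C)=CCc1c(O)c2c(c3c1O[C@H]1c4cc5c(cc4OC[C@@H]31)OC(C)(C)C=C5)C=CC(C)(C)O2 | target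

**Step count**
- Total step count: 15.
- Longest linear sequence: 12 steps (1–6, then 10–15).

**Steps most likely to fail**

1. **Step 12 (key step).**
   - What may go wrong: the phenoxide carbon may reach the rear of C6a too slowly. Base-induced elimination toward C6, ionisation with migration of ring A, or C-allylation of the phenoxide by the π-allyl palladium species could then take over.
   - Fallback (known chemistry; sets out from 7 and 14, comes back at 19): the titanium-promoted formal [3+2] cycloaddition of 2H-chromenes with 2-alkoxy-1,4-benzoquinones, which is established for pterocarpans, including chiral-diol-modified variants. Phenol 7 is desilylated (Bu4NF, AcOH) to 2-(allyloxy)-3-(3-methylbut-2-enyl)benzene-1,4-diol F1. This is oxidised (Ag2O, Et2O) to 2-(allyloxy)-3-(3-methylbut-2-enyl)-1,4-benzoquinone F2. F2 and chromene 14 are combined with TiCl4/Ti(OiPr)4 and the appropriate TADDOL enantiomer in CH2Cl2 at −78 °C. Chromene C3 adds to C5 of the chelated quinone and the adjacent quinone oxygen captures the benzylic cation, which should give the cis-fused (6aR,11aR)-9-(allyloxy)-2-bromo-8-hydroxy-10-(3-methylbut-2-enyl)-3-(triisopropylsilyloxy)pterocarpan F3. Its enantiomeric purity is raised by crystallisation or chiral-phase chromatography if needed. O8 is propargylated as in step 5 to give the 8-(2-methylbut-3-yn-2-yloxy) ether F4. The allyl ether is then removed with Pd(PPh3)4 and p-TolSO2Na to give 19.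

2. **Step 9.**
   - What may go wrong: facial selectivity may be poor on a chromene without C2 substituents, and the very acid-labile, electron-rich epoxide may hydrolyse or rearrange during reaction and work-up.
   - Fallback (resolution in place of asymmetric catalysis, with the epoxide never isolated; sets out from 14, comes back at 16): NBS in aqueous DMSO converts 14 into (±)-trans-3,6-dibromo-7-(triisopropylsilyloxy)chroman-4-ol F5. Lipase-catalysed acetylation with vinyl acetate separates the enantiomers as (3R,4R)-3,6-dibromo-7-(triisopropylsilyloxy)chroman-4-ol F6 and the (3S,4S)-acetate F7. If the enzyme prefers the other enantiomer, the (3R,4R)-acetate is methanolysed to F6. F6, phenol 10 and K2CO3 in MeCN close the bromohydrin to 15 in the flask, where it is opened at once to give 16.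

3. **Step 4.**
   - What may go wrong: hydrogen may migrate instead of aryl (ester formation), or the acid may induce addition of methanol to the prenyl double bond.
   - Fallback (oxidation moved before the allylation so that a free ortho phenoxide drives a classical alkaline Dakin reaction; sets out from 4, comes back at 9): 4 is treated with H2O2 and NaOH in THF–H2O at 0 °C to give 3-(3-methylbut-2-enyl)-4-(triisopropylsilyloxy)benzene-1,2-diol F8. The bulky tertiary electrophile of step 5 (8, CuCl2·2H2O, DBU) should then alkylate the less hindered hydroxyl, giving 2-(2-methylbut-3-yn-2-yloxy)-6-(3-methylbut-2-enyl)-5-(triisopropylsilyloxy)phenol F9. The remaining hindered hydroxyl is allylated (allyl bromide, K2CO3, acetone) to give 9.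

**Further compounds**

F1 | step 12 | 2-(allyloxy)-3-(3-methylbut-2-enyl)benzene-1,4-diol | Oc1ccc(O)c(CC=C(C)C)c1OCC=C
F2 | step 12 | 2-(allyloxy)-3-(3-methylbut-2-enyl)-1,4-benzoquinone | O=C1C=CC(=O)C(CC=C(C)C)=C1OCC=C
F3 | step 12 | (6aR,11aR)-9-(allyloxy)-2-bromo-8-hydroxy-10-(3-methylbut-2-enyl)-3-(triisopropylsilyloxy)pterocarpan | CC(C)=CCc1c(OCC=C)c(O)cc2c1O[C@H]1c3cc(Br)c(O[Si](C(C)C)(C(C)C)C(C)C)cc3OC[C@@H]21
F4 | step 12 | (6aR,11aR)-9-(allyloxy)-2-bromo-8-(2-methylbut-3-yn-2-yloxy)-10-(3-methylbut-2-enyl)-3-(triisopropylsilyloxy)pterocarpan | CC(C)=CCc1c(OCC=C)c(OC(C)(C)C#C)cc2c1O[C@H]1c3cc(Br)c(O[Si](C(C)C)(C(C)C)C(C)C)cc3OC[C@@H]21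
F5 | step 9 | (±)-trans-3,6-dibromo-7-(triisopropylsilyloxy)chroman-4-ol | OC1c2cc(Br)c(O[Si](C(C)C)(C(C)C)C(C)C)cc2OCC1Br
F6 | step 9 | (3R,4R)-3,6-dibromo-7-(triisopropylsilyloxy)chroman-4-ol | O[C@@H]1c2cc(Br)c(O[Si](C(C)C)(C(C)C)C(C)C)cc2OC[C@H]1Br
F7 | step 9 | (3S,4S)-3,6-dibromo-7-(triisopropylsilyloxy)chroman-4-yl acetate | CC(=O)O[C@H]1c2cc(Br)c(O[Si](C(C)C)(C(C)C)C(C)C)cc2OC[C@@H]1Br
F8 | step 4 | 3-(3-methylbut-2-enyl)-4-(triisopropylsilyloxy)benzene-1,2-diol | Oc1ccc(O[Si](C(C)C)(C(C)C)C(C)C)c(CC=C(C)C)c1O
F9 | step 4 | 2-(2-methylbut-3-yn-2-yloxy)-6-(3-methylbut-2-enyl)-5-(triisopropylsilyloxy)phenol | C#CC(C)(C)Oc1ccc(O[Si](C(C)C)(C(C)C)C(C)C)c(CC=C(C)C)c1O
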